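## The problem

The target is a linear trimer of 7,8,4′-trihydroxyflavan units. Two flavan-3-ols (top and middle) are each bonded through C4 to C6 of the unit below, and the bottom unit is a flavan-3,4-diol. There are nine stereocentres: (2R,3R,4S) in the top and middle units (2α-aryl, 3α-OH, 4β-aryl, so 2,3-cis-3,4-trans) and (2R,3R,4R) in the bottom unit (all-cis).

Within an upper unit the three centres are contiguous. The C4 aryl group can steer oxygen onto the opposite face of C3, and the C3 oxygen can deliver the C2 aryl group to its own face. C4 itself is four bonds from the nearest stereocentre of the unit below, so the substrate cannot set it. In the bottom unit both diol oxygens are cis to the C2 aryl group, which a direct dihydroxylation of a flav-3-ene does not give.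

The fragile features are:
- nine phenols in catechol-type arrays (air and base);
- the interflavan C4–C6 bonds and the benzylic C2–O1 ethers (acid);
- the benzylic C4–OH of the bottom unit (acid ionisation, hydrogenolysis).

The feature that opens a short route is that C4 of each upper unit is a diarylmethine whose two rings both carry an oxygen para to it: C7–O of its own benzo ring through C4a, and O1 of the lower unit through C6. C4a is also next to C8a–O1, so a vinyl group on O1 holds its β-carbon, the future C3, beside a strongly stabilised C4 cation.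

## Retrosynthesis

**Deprotection (28 from 27 from 26).** The nine phenols are freed last from benzyl ethers 27. The bottom diol is masked in 26 as a cyclic carbonate, which is cleaved first. A benzylic carbonate C4–O bond would be hydrogenolysed, whereas the free alcohol should survive neutral conditions. The carbonate is kept through the route because it makes the bottom C4–O bond inert to the acid of the ring-forming steps.

**C2–aryl and C3–O of the top unit (26 from chromene 24 through epoxide 25).** Cutting these two bonds leaves a 4-aryl-4H-chromene with C4 as its only stereocentre. The forward sequence uses the two relays named above: epoxidation anti to the 4β-aryl group, then syn transfer of the aryl group from an aluminium centre bound to the epoxide oxygen. Closing O1–C2 from an open-chain diol, or hydroborating a 2-aryl chromene, would give mainly the 2,3-trans series. The forward step must transfer the aryl group faster than the enol-ether epoxide rearranges.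

**C3–C4 of the top unit (24 from carbinol 23, key step).** Cutting C3–C4 opens the pyran ring to a benzhydrol carrying an O-vinyl group on the neighbouring ring carbon. Ionisation gives a cation stabilised by both para oxygens, and the vinyl ether β-carbon closes the ring. The alternative cut at C4–C6 is the classical flavan-4-yl cation coupling. It needs a complete upper unit as electrophile, and the 7,8-dioxygenated series ionises poorly. The precursor 23 has one ring and one stereocentre fewer. The forward step must ionise the carbinol before the vinyl ether is protonated and must choose one face of a planar cation.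

**Carbinol C–C bond (23 from iodide 21 and aldehyde 3).** The carbinol is cut on the side of the lower unit. C6 of the middle unit in 20 is the one strongly activated free position (para to O1, ortho to the 7-benzyloxy group), so iodination should give 21 directly. The partner is then the small aldehyde 3, which already carries the vinyl ether, so no phenol has to be vinylated beside an ionisable benzhydrol. The opposite cut would need formylation of the dimer and a regiodefined aryl-metal of the small ring. The forward step must add the aryl Grignard to the aldehyde without touching the carbonate. The middle 3-OH of 20 is left free: it is deprotonated before exchange, cannot reach the cation, and costs one extra equivalent of alane.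

**Middle unit (20 from chromene 18 through epoxide 19; 18 from carbinol 17; 17 from iodide 15 and aldehyde 3).** The same three operations build the middle unit on the bottom unit. The cyclisation is therefore first tested on the cheaper monomer.

**Bottom unit (15 from carbonate 14, 14 from flav-3-ene 12).** Iodination of 14 should go to C6 for the same reason as above. Both C–O bonds of the all-cis carbonate are cut back to the alkene 12. Bromonium formation anti to the C2 aryl group and attack of water at benzylic C4 put the 4-OH cis to the aryl group. Carboxylation of that oxygen and intramolecular displacement of bromide with inversion then bring the C3 oxygen to the same face. Osmylation or epoxide opening would place at least one oxygen trans to the aryl group.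

**Flavene (12 from flavanol 10 from flavanone 9; 9 from chromone 7 and boronic acid 8; 7 from 5 from gallacetophenone 4).** The only stereocentre of the bottom unit that needs a catalyst is C2. It is set by asymmetric conjugate addition of 8 to chromone 7. Reduction and dehydration move the unsaturation to C3=C4.

**Aldehyde (3 from 2 from 1).** The vinyl ether is put on the chelated phenol of 2, which comes from selective dibenzylation of 2,3,4-trihydroxybenzaldehyde 1.

## Roads not taken

**Alternative 1:** The C2–C3 and C2–aryl bonds of the middle unit are made on an open chain. Dichloromethyllithium inserts a carbon between C3 and boron, and 4-benzyloxyphenylmagnesium bromide then displaces chloride by a second 1,2-shift, giving A1. Oxidation of the C–B bond and an intramolecular aryl ether closure at the bromide would then complete the pyran ring.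
- Merits: each centre is set by a stereospecific migration under control of the diol on boron. This is established chemistry, and here this road is better than the chosen plan, whose C4 control is untested.
- Weak points: the boron-bearing carbon has a β-benzyloxy group that can eliminate with boron; the carbon is crowded by the diarylmethine; the benzylic α-chloroboronate can epimerise; the late ether closure joins a hindered secondary alcohol to an aryl bromide flanked by oxygen. The chain has to be built by earlier homologations and the whole sequence run twice.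
- Comparison: the chosen plan offers convergence instead. The benzo ring and O1 arrive together in aldehyde 3, and one step turns the carbinol into the ring.

**Alternative 2:** The C4–C4a and O1–C2 bonds are cut, and the benzo ring is grown from cyclohexane-1,2-dione. A diarylprolinol silyl ether activates a dimer-derived enal as its iminium ion, the dione adds at C4 and closes as the lactol A2.
- Merits: the C4 centre comes from a known type of enantioselective organocatalysis. That is a real advantage over the chosen key step.
- Weak points: A2 carries a cyclohexenone where the 7,8-dioxygenated benzene ring must be. Aromatisation by dehydrogenation has to be done in a molecule full of electron-rich benzylic methines, followed by double benzylation and dehydration of the lactol. The enal itself needs formylation and olefination of the dimer. The same epoxidation and arylation would still follow.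
- Comparison: the chosen plan brings the aromatic ring in at the correct oxidation level and needs no redox correction.

**Alternative 3:** The O1–C2 bond is formed by ring expansion. In a dihydrobenzofuran precursor the ring oxygen displaces a C2 mesylate under Zn(OAc)2, and acetate opens the bridged oxonium ion at C3 to give A3.
- Merits: the step is stereospecific (two inversions) and gives the fully assembled, protected trimer without an enol ether or epoxide. In this respect it is at least as good as the chosen end-game.
- Weak points: an aryl ether oxygen is a poor neighbouring group. The benzylic C2 terminus of the oxonium ion is the more electrophilic one, so acetate attack there, or direct SN1 substitution, would return a five-membered ring. The pivalate is needed to temper this and adds protecting-group steps. The three contiguous centres of the dihydrobenzofuran must already be in place on the dimer, so the stereochemical burden is moved, not removed.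
- Comparison: the chosen plan builds its precursor in one step from iodide and aldehyde, and the regiochemistry of its ring closure is unambiguous.

Key step: step 15

Remarks on the chemistry:
- α and β refer to the usual flavan drawing (benzo ring left, O1 up); with 2R configuration the C2 aryl group is α. At C4 of the upper units and at C3 of the carbonate the R/S letter changes with the protecting groups while the geometry stays the same, so these centres are described by α/β and by the SMILES.
- The sense of induction in step 5 is assumed by analogy with cyclic enones; if it proves opposite for the chromone, the antipodal ligand is used.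
- The catalyst enantiomer for steps 11 and 15 is the one that gives the 4β product, to be identified in step 11.
- Tris[4-(benzyloxy)phenyl]alane is prepared beforehand from commercial 4-benzyloxyphenylmagnesium bromide and AlCl3.
- Carbinols 17 and 23 are used as mixtures of epimers at the carbinol carbon, which is planar in the next step.

## Route

Step 1
Reactants: 1 2,3,4-trihydroxybenzaldehyde
Product: 2 3,4-bis(benzyloxy)-2-hydroxybenzaldehyde
Conditions: BnBr (2.1 equiv), K2CO3 (2.2 equiv), DMF, rt
Reagents that add atoms: benzyl bromide BrCc1ccccc1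
Why: Williamson etherification; the 2-OH is hydrogen-bonded to the formyl group and is the least nucleophilic, so two equivalents of bromide should take the 4- and 3-oxygens.

Step 2
Reactants: 2 3,4-bis(benzyloxy)-2-hydroxybenzaldehyde
Product: 3 3,4-bis(benzyloxy)-2-(vinyloxy)benzaldehyde
Conditions: vinyl acetate (3 equiv), [Ir(cod)Cl]2 (1 mol%), Na2CO3 (0.6 equiv), toluene, 100 °C
Reagents that add atoms: vinyl acetate C=COC(C)=O
Why: Iridium-catalysed transfer vinylation of a phenol with vinyl acetate; the mildly basic conditions should leave the aldehyde and benzyl ethers untouched.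

Step 3
Reactants: 4 2,3,4-trihydroxyacetophenone (gallacetophenone)
Product: 5 1-[3,4-bis(benzyloxy)-2-hydroxyphenyl]ethanone
Conditions: BnBr (2.1 equiv), K2CO3 (2.2 equiv), DMF, rt
Reagents that add atoms: benzyl bromide BrCc1ccccc1
Why: Williamson etherification with the same chelation-based selectivity as in step 1; the hydrogen-bonded 2-OH stays free.

Step 4
Reactants: 5 1-[3,4-bis(benzyloxy)-2-hydroxyphenyl]ethanone
Product: 7 7,8-bis(benzyloxy)-4H-chromen-4-one, via enaminone 6 (not isolated)
Conditions: Me2NCH(OMe)2, toluene, 100 °C; then conc. HCl, CH2Cl2, 40 °C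
Reagents that add atoms: N,N-dimethylformamide dimethyl acetal COC(OC)N(C)C
Why: Condensation of the methyl ketone with the amide acetal gives the enaminone; acid then promotes conjugate addition of the phenol and loss of dimethylamine (standard chromone synthesis).

Step 5
Reactants: 7 7,8-bis(benzyloxy)-4H-chromen-4-one; 8 4-(benzyloxy)phenylboronic acid
Product: 9 (2S)-7,8-bis(benzyloxy)-2-[4-(benzyloxy)phenyl]chroman-4-one
Conditions: 8 (2 equiv), Pd(OCOCF3)2 (5 mol%), (R)-4-tert-butyl-2-(pyridin-2-yl)-4,5-dihydrooxazole (6 mol%), NH4PF6 (30 mol%), H2O (5 equiv), ClCH2CH2Cl, 60 °C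
Reagents that add atoms: none
Why: Palladium-catalysed asymmetric conjugate addition of an arylboronic acid to a chromone; the arylpalladium species adds to C2 on the face fixed by the pyridine-oxazoline ligand, and protonation of the palladium enolate gives the 2S flavanone.

Step 6
Reactants: 9 (2S)-7,8-bis(benzyloxy)-2-[4-(benzyloxy)phenyl]chroman-4-one
Product: 10 (2S,4S)-7,8-bis(benzyloxy)-2-[4-(benzyloxy)phenyl]chroman-4-ol
Conditions: NaBH4, MeOH/THF, 0 °C
Reagents that add atoms: none
Why: Hydride reduction of the ketone, expected to give mainly the 2,4-cis alcohol; the C4 centre is removed in step 7, so its ratio does not matter, and the neutral cold conditions should not open the flavanone ring.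

Step 7
Reactants: 10 (2S,4S)-7,8-bis(benzyloxy)-2-[4-(benzyloxy)phenyl]chroman-4-ol
Product: 12 (2S)-7,8-bis(benzyloxy)-2-[4-(benzyloxy)phenyl]-2H-chromene, via mesylate 11 (not isolated)
Conditions: MsCl, Et3N (3 equiv), CH2Cl2, 0 °C → rt
Reagents that add atoms: none
Why: Sulfonylation of the p-alkoxybenzylic alcohol and amine-buffered elimination give the C3=C4 alkene; keeping the medium basic avoids acid ionisation of the C2–O1 bond, so C2 should stay intact.

Step 8
Reactants: 12 (2S)-7,8-bis(benzyloxy)-2-[4-(benzyloxy)phenyl]-2H-chromene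
Product: 14 (2R,3S,4R)-7,8-bis(benzyloxy)-2-[4-(benzyloxy)phenyl]chroman-3,4-diyl carbonate (all-cis), via bromohydrin 13 (not isolated)
Conditions: NBS, THF/H2O, 0 °C; solvent exchange; then Cs2CO3, CO2 (1 atm), DMF, 40 °C
Reagents that add atoms: water O; carbon dioxide O=C=O
Why: Bromohydrin formation followed by carboxylative cyclisation of a halohydrin. The bromonium ion forms anti to the C2 aryl group and water opens it at benzylic C4, giving 3β-Br and 4α-OH. The caesium alkoxide takes up CO2 and the carbonate oxygen displaces bromide at C3 with inversion, so both oxygens end cis to the aryl group.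

Step 9
Reactants: 14 (2R,3S,4R)-7,8-bis(benzyloxy)-2-[4-(benzyloxy)phenyl]chroman-3,4-diyl carbonate
Product: 15 (2R,3S,4R)-7,8-bis(benzyloxy)-2-[4-(benzyloxy)phenyl]-6-iodochroman-3,4-diyl carbonate
Conditions: NIS (1.05 equiv), CF3CO2H (10 mol%), MeCN/CH2Cl2, 0 °C → rt
Reagents that add atoms: N-iodosuccinimide O=C1CCC(=O)N1I
Why: Electrophilic aromatic iodination; C6 is para to O1 and ortho to the 7-benzyloxy group and is the most activated free position, ahead of C5 and the 4-benzyloxyphenyl ring.

Step 10
Reactants: 15 (2R,3S,4R)-7,8-bis(benzyloxy)-2-[4-(benzyloxy)phenyl]-6-iodochroman-3,4-diyl carbonate; 3 3,4-bis(benzyloxy)-2-(vinyloxy)benzaldehyde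
Product: 17 carbonate 14 bearing at C6 a [3,4-bis(benzyloxy)-2-(vinyloxy)phenyl](hydroxy)methyl group (both carbinol epimers), via aryl Grignard 16 (not isolated)
Conditions: i-PrMgCl·LiCl (1.1 equiv), THF, −20 °C; then 3 (1.5 equiv), −40 → 0 °C; aq. NH4Cl
Reagents that add atoms: none
Why: Iodine–magnesium exchange, helped by the ortho benzyloxy group, then Grignard 1,2-addition; at low temperature the aldehyde should react far faster than the hindered cyclic carbonate.

Step 11
Reactants: 17 carbonate 14 bearing at C6 a [3,4-bis(benzyloxy)-2-(vinyloxy)phenyl](hydroxy)methyl group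
Product: 18 7,8-bis(benzyloxy)-4H-chromene carrying at C4, on the β face, C6 of carbonate 14
Conditions: imidodiphosphorimidate HN[P(=NSO2CF3)(O2Ar*)]2, Ar*O2 = 3,3′-bis[3,5-bis(trifluoromethyl)phenyl]-1,1′-binaphthalene-2,2′-diolate (5 mol%), 5 Å MS, CH2Cl2, −60 °C, 0.005 M; Et3N quench
Reagents that add atoms: none
Why: Proposed new method: the acid ionises the benzhydrol to a cation stabilised by two para oxygens, the vinyl ether β-carbon attacks it in a 6-endo closure forming C3–C4, and loss of the C3 proton gives the enol ether; the face of the cation, and so C4, is chosen by the confined chiral anion. The closest known types are acid-promoted capture of benzhydryl cations by enol ethers and chiral-phosphate-controlled additions to ortho-quinone methides.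

Step 12
Reactants: 18 7,8-bis(benzyloxy)-4H-chromene carrying at C4, on the β face, C6 of carbonate 14
Product: 20 protected dimer with middle unit 2α-[4-(benzyloxy)phenyl]-3α-hydroxy-7,8-bis(benzyloxy)chroman-4β-yl on C6 of carbonate 14, via epoxide 19 (not isolated)
Conditions: dimethyldioxirane, acetone/CH2Cl2, −40 °C; evaporate cold; then (4-BnOC6H4)3Al (3 equiv), toluene, −78 → 0 °C
Reagents that add atoms: dimethyldioxirane CC1(C)OO1; tris[4-(benzyloxy)phenyl]alane c1ccccc1COc1ccc(cc1)[Al](c1ccc(OCc2ccccc2)cc1)c1ccc(OCc2ccccc2)cc1
Why: The dioxirane epoxidises the enol ether anti to the 4β-aryl group, setting 3α-O. The alane binds the epoxide oxygen, opens the C2–O bond and transfers an aryl group to C2 from the same face (syn C-arylation known for glycal epoxides), setting 2α-aryl cis to the 3-OH.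

Step 13
Reactants: 20 protected dimer
Product: 21 protected dimer iodinated at C6 of the middle unit
Conditions: NIS (1.05 equiv), CF3CO2H (10 mol%), MeCN/CH2Cl2, 0 °C
Reagents that add atoms: N-iodosuccinimide O=C1CCC(=O)N1I
Why: Electrophilic aromatic iodination; C6 of the middle unit is the only free position that is para to a ring oxygen and ortho to a benzyloxy group, while C6 of the bottom unit is already substituted.

Step 14
Reactants: 21 protected dimer iodinated at C6 of the middle unit; 3 3,4-bis(benzyloxy)-2-(vinyloxy)benzaldehyde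
Product: 23 protected dimer bearing at C6 of the middle unit a [3,4-bis(benzyloxy)-2-(vinyloxy)phenyl](hydroxy)methyl group (both carbinol epimers), via aryl Grignard 22 (not isolated)
Conditions: MeMgCl (1.0 equiv), THF, −30 °C; i-PrMgCl·LiCl (1.2 equiv), −20 °C; then 3 (2 equiv), −40 → 0 °C; aq. NH4Cl
Reagents that add atoms: none
Why: The free 3-OH is first converted into its magnesium alkoxide; iodine–magnesium exchange and Grignard 1,2-addition to the aldehyde then follow as in step 10.

Step 15
Reactants: 23 protected dimer bearing at C6 of the middle unit a [3,4-bis(benzyloxy)-2-(vinyloxy)phenyl](hydroxy)methyl group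
Product: 24 7,8-bis(benzyloxy)-4H-chromene carrying at C4, on the β face, C6 of the middle unit of the protected dimer
Conditions: imidodiphosphorimidate HN[P(=NSO2CF3)(O2Ar*)]2 as in step 11 (5–10 mol%), 5 Å MS, CH2Cl2, −60 °C, 0.005 M; Et3N quench
Reagents that add atoms: none
Why: Proposed new method: the acid ionises the benzhydrol to a cation stabilised by the 7-benzyloxy group of the top ring (para to C4a) and by O1 of the middle unit (para to C6), held as an ion pair in the pocket of the chiral anion; both carbinol epimers give the same cation. The β-carbon of the aryl vinyl ether on the adjacent ring carbon attacks the cationic carbon, forming C3–C4 and an O1=C2 oxocarbenium ion, which gives up its C3 proton to the anion to leave the C2=C3 enol ether and return the acid. The closest known types are acid-promoted alkylation of enol ethers by benzhydryl cations and chiral-phosphate-controlled additions to ortho-quinone methides; the enantioselective version on a cation with no hydrogen-bonding handle has not been shown. The pyran ring closes in the 6-endo-trig mode, with both alkene carbons inside the new ring. The new stereocentre C4 is set by the face of the planar cation that the alkene reaches; the stereocentres of the dimer are at least four bonds away, so the counteranion is the controlling element. The step needs ionisation to outrun C-protonation of the vinyl ether, which would lead to an acetal with the carbinol oxygen. The cation is very stable, and a strong acid favours ionisation over the slower protonation of a weakly basic aryl vinyl ether. High dilution and molecular sieves suppress intermolecular arene capture and return of water, and the carbonate keeps the bottom C4–O bond from ionising.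

Step 16
Reactants: 24 7,8-bis(benzyloxy)-4H-chromene carrying at C4, on the β face, C6 of the middle unit of the protected dimer
Product: 26 protected trimer (nine benzyl ethers; bottom 3,4-carbonate; top and middle 3-OH free), via epoxide 25 (not isolated)
Conditions: dimethyldioxirane, acetone/CH2Cl2, −40 °C; evaporate cold; then (4-BnOC6H4)3Al (4 equiv), toluene, −78 → 0 °C
Reagents that add atoms: dimethyldioxirane CC1(C)OO1; tris[4-(benzyloxy)phenyl]alane c1ccccc1COc1ccc(cc1)[Al](c1ccc(OCc2ccccc2)cc1)c1ccc(OCc2ccccc2)cc1
Why: As in step 12: epoxidation anti to the 4β-aryl group sets 3α-O, and syn aryl transfer from the aluminium centre bound to that oxygen sets 2α-aryl; one extra equivalent of alane is spent on the free middle 3-OH.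

Step 17
Reactants: 26 protected trimer
Product: 27 nona-O-benzyl trimer with free bottom 3,4-diol
Conditions: K2CO3 (0.2 equiv), MeOH/THF, rt
Reagents that add atoms: none
Why: Base-catalysed transesterification of the cyclic carbonate with methanol; it is done before hydrogenolysis because the benzylic carbonate C4–O bond would otherwise be cleaved by hydrogen.

Step 18
Reactants: 27 nona-O-benzyl trimer with free bottom 3,4-diol
Product: 28 target trimer (CNP0140823.1)
Conditions: H2 (1 atm), Pd(OH)2/C, THF/MeOH, rt
Reagents that add atoms: none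
Why: Hydrogenolysis of nine aryl benzyl ethers under neutral conditions, which should leave the free benzylic C4–OH, the C2–O1 ethers and the interflavan bonds in place; no stereocentre is touched.

## Compound list

1 | 2,3,4-trihydroxybenzaldehyde | O=Cc1ccc(O)c(O)c1O | starting material
2 | 3,4-bis(benzyloxy)-2-hydroxybenzaldehyde | O=Cc1ccc(OCc2ccccc2)c(OCc2ccccc2)c1O | intermediate
3 | 3,4-bis(benzyloxy)-2-(vinyloxy)benzaldehyde | O=Cc1ccc(OCc2ccccc2)c(OCc2ccccc2)c1OC=C | intermediate
4 | 2,3,4-trihydroxyacetophenone (gallacetophenone) | CC(=O)c1ccc(O)c(O)c1O | starting material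
5 | 1-[3,4-bis(benzyloxy)-2-hydroxyphenyl]ethanone | CC(=O)c1ccc(OCc2ccccc2)c(OCc2ccccc2)c1O | intermediate
6 | (E)-1-[3,4-bis(benzyloxy)-2-hydroxyphenyl]-3-(dimethylamino)prop-2-en-1-one | CN(C)/C=C/C(=O)c1ccc(OCc2ccccc2)c(OCc2ccccc2)c1O | intermediate
7 | 7,8-bis(benzyloxy)-4H-chromen-4-one | O=C1C=COc2c1ccc(OCc1ccccc1)c2OCc1ccccc1 | intermediate
8 | 4-(benzyloxy)phenylboronic acid | OB(O)c1ccc(OCc2ccccc2)cc1 | starting material
9 | (2S)-7,8-bis(benzyloxy)-2-[4-(benzyloxy)phenyl]chroman-4-one | O=C1C[C@@H](c2ccc(OCc3ccccc3)cc2)Oc2c1ccc(OCc1ccccc1)c2OCc1ccccc1 | intermediate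
10 | (2S,4S)-7,8-bis(benzyloxy)-2-[4-(benzyloxy)phenyl]chroman-4-ol (2,4-cis) | O[C@H]1C[C@@H](c2ccc(OCc3ccccc3)cc2)Oc2c1ccc(OCc1ccccc1)c2OCc1ccccc1 | intermediate
11 | (2S,4S)-7,8-bis(benzyloxy)-2-[4-(benzyloxy)phenyl]chroman-4-yl methanesulfonate | CS(=O)(=O)O[C@H]1C[C@@H](c2ccc(OCc3ccccc3)cc2)Oc2c1ccc(OCc1ccccc1)c2OCc1ccccc1 | intermediate
12 | (2S)-7,8-bis(benzyloxy)-2-[4-(benzyloxy)phenyl]-2H-chromene | C1=C[C@@H](c2ccc(OCc3ccccc3)cc2)Oc2c1ccc(OCc1ccccc1)c2OCc1ccccc1 | intermediate
13 | (2R,3S,4R)-7,8-bis(benzyloxy)-2-[4-(benzyloxy)phenyl]-3-bromochroman-4-ol (2α-aryl, 3β-Br, 4α-OH) | O[C@H]1[C@H](Br)[C@@H](c2ccc(OCc3ccccc3)cc2)Oc2c1ccc(OCc1ccccc1)c2OCc1ccccc1 | intermediate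
14 | (2R,3S,4R)-7,8-bis(benzyloxy)-2-[4-(benzyloxy)phenyl]chroman-3,4-diyl carbonate (all-cis) | c3cc4c(c(OCc5ccccc5)c3OCc5ccccc5)O[C@H](c3ccc(OCc5ccccc5)cc3)[C@H](O6)[C@@H]4OC6=O | intermediate
15 | 6-iodo derivative of 14 | Ic3cc4c(c(OCc5ccccc5)c3OCc5ccccc5)O[C@H](c3ccc(OCc5ccccc5)cc3)[C@H](O6)[C@@H]4OC6=O | intermediate
16 | 6-(chloromagnesio) derivative of 14 | Cl[Mg]c3cc4c(c(OCc5ccccc5)c3OCc5ccccc5)O[C@H](c3ccc(OCc5ccccc5)cc3)[C@H](O6)[C@@H]4OC6=O | intermediate
17 | carbonate 14 bearing at C6 a [3,4-bis(benzyloxy)-2-(vinyloxy)phenyl](hydroxy)methyl group, both carbinol epimers | C=COc1c(OCc5ccccc5)c(OCc5ccccc5)ccc1C(O)c3cc4c(c(OCc5ccccc5)c3OCc5ccccc5)O[C@H](c3ccc(OCc5ccccc5)cc3)[C@H](O6)[C@@H]4OC6=O | intermediate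
18 | 7,8-bis(benzyloxy)-4H-chromene with C6 of carbonate 14 at C4 (β) | C2=C[C@@H](c3cc4c(c(OCc5ccccc5)c3OCc5ccccc5)O[C@H](c3ccc(OCc5ccccc5)cc3)[C@H](O6)[C@@H]4OC6=O)c3ccc(OCc5ccccc5)c(OCc5ccccc5)c3O2 | intermediate
19 | 2α,3α-epoxide of 18 | O1[C@H]2[C@H](O2)[C@@H](c3cc4c(c(OCc5ccccc5)c3OCc5ccccc5)O[C@H](c3ccc(OCc5ccccc5)cc3)[C@H](O6)[C@@H]4OC6=O)c2ccc(OCc5ccccc5)c(OCc5ccccc5)c21 | intermediate
20 | protected dimer: middle unit 2α-[4-(benzyloxy)phenyl]-3α-hydroxy-7,8-bis(benzyloxy)chroman-4β-yl on C6 of carbonate 14 | C(c5ccccc5)Oc1ccc([C@H]2Oc3c(ccc(OCc5ccccc5)c3OCc5ccccc5)[C@H](c3cc4c(c(OCc5ccccc5)c3OCc5ccccc5)O[C@H](c3ccc(OCc5ccccc5)cc3)[C@H](O6)[C@@H]4OC6=O)[C@H]2O)cc1 | intermediate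
21 | protected dimer 20 iodinated at C6 of the middle unit | C(c5ccccc5)Oc1ccc([C@H]2Oc3c(cc(I)c(OCc5ccccc5)c3OCc5ccccc5)[C@H](c3cc4c(c(OCc5ccccc5)c3OCc5ccccc5)O[C@H](c3ccc(OCc5ccccc5)cc3)[C@H](O6)[C@@H]4OC6=O)[C@H]2O)cc1 | intermediate
22 | chloromagnesium alkoxide of 20 with a chloromagnesio group at C6 of the middle unit | C(c5ccccc5)Oc1ccc([C@H]2Oc3c(cc([Mg]Cl)c(OCc5ccccc5)c3OCc5ccccc5)[C@H](c3cc4c(c(OCc5ccccc5)c3OCc5ccccc5)O[C@H](c3ccc(OCc5ccccc5)cc3)[C@H](O6)[C@@H]4OC6=O)[C@H]2O[Mg]Cl)cc1 | intermediate
23 | protected dimer bearing at C6 of the middle unit a [3,4-bis(benzyloxy)-2-(vinyloxy)phenyl](hydroxy)methyl group, both carbinol epimers | C=COc1c(OCc5ccccc5)c(OCc5ccccc5)ccc1C(O)c3cc4c(c(OCc5ccccc5)c3OCc5ccccc5)O[C@H](c3ccc(OCc5ccccc5)cc3)[C@H](O)[C@H]4c3cc4c(c(OCc5ccccc5)c3OCc5ccccc5)O[C@H](c3ccc(OCc5ccccc5)cc3)[C@H](O6)[C@@H]4OC6=O | intermediate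
24 | 7,8-bis(benzyloxy)-4H-chromene with C6 of the middle unit of the protected dimer at C4 (β) | C2=C[C@@H](c3cc4c(c(OCc5ccccc5)c3OCc5ccccc5)O[C@H](c3ccc(OCc5ccccc5)cc3)[C@H](O)[C@H]4c3cc4c(c(OCc5ccccc5)c3OCc5ccccc5)O[C@H](c3ccc(OCc5ccccc5)cc3)[C@H](O6)[C@@H]4OC6=O)c3ccc(OCc5ccccc5)c(OCc5ccccc5)c3O2 | intermediate
25 | 2α,3α-epoxide of 24 | O1[C@H]2[C@H](O2)[C@@H](c3cc4c(c(OCc5ccccc5)c3OCc5ccccc5)O[C@H](c3ccc(OCc5ccccc5)cc3)[C@H](O)[C@H]4c3cc4c(c(OCc5ccccc5)c3OCc5ccccc5)O[C@H](c3ccc(OCc5ccccc5)cc3)[C@H](O6)[C@@H]4OC6=O)c2ccc(OCc5ccccc5)c(OCc5ccccc5)c21 | intermediate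
26 | protected trimer: nine benzyl ethers, bottom 3,4-carbonate, top and middle 3-OH free | C(c5ccccc5)Oc1ccc([C@H]2Oc3c(ccc(OCc5ccccc5)c3OCc5ccccc5)[C@H](c3cc4c(c(OCc5ccccc5)c3OCc5ccccc5)O[C@H](c3ccc(OCc5ccccc5)cc3)[C@H](O)[C@H]4c3cc4c(c(OCc5ccccc5)c3OCc5ccccc5)O[C@H](c3ccc(OCc5ccccc5)cc3)[C@H](O6)[C@@H]4OC6=O)[C@H]2O)cc1 | intermediate
27 | nona-O-benzyl trimer with free bottom 3,4-diol | C(c5ccccc5)Oc1ccc([C@H]2Oc3c(ccc(OCc5ccccc5)c3OCc5ccccc5)[C@H](c3cc4c(c(OCc5ccccc5)c3OCc5ccccc5)O[C@H](c3ccc(OCc5ccccc5)cc3)[C@H](O)[C@H]4c3cc4c(c(OCc5ccccc5)c3OCc5ccccc5)O[C@H](c3ccc(OCc5ccccc5)cc3)[C@H](O)[C@@H]4O)[C@H]2O)cc1 | intermediate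
28 | CNP0140823.1: top and middle units (2R,3R,4S), bottom unit (2R,3R,4R) | Oc1ccc([C@H]2Oc3c(ccc(O)c3O)[C@H](c3cc4c(c(O)c3O)O[C@H](c3ccc(O)cc3)[C@H](O)[C@H]4c3cc4c(c(O)c3O)O[C@H](c3ccc(O)cc3)[C@H](O)[C@@H]4O)[C@H]2O)cc1 | target

## Step count and least certain steps

Total: 18 steps. Longest linear sequence: 16 steps (from 4 through steps 3–18). Aldehyde 3 is made in two steps and used twice.

**Step 15 (key step).** The vinyl ether may be protonated before the carbinol ionises, leading to acetal formation with the carbinol oxygen and loss of the two-carbon unit. The ion pair may also give poor facial selectivity at C4, or the cation may be captured by another molecule. Fallback with known chemistry, from 21 back to 24: the aryl Grignard 22 is added to 3,4-bis(benzyloxy)-2-[(tert-butoxycarbonyl)oxy]benzaldehyde F1 (from 2 and Boc2O). Transfer of the carbonate to the new alkoxide and elimination release an ortho-quinone methide, which is trapped by ethyl vinyl ether in a [4+2] cycloaddition to the top-unit 2-ethoxy-4-arylchroman F2. The C4 epimers are diastereomers and would be separated by chromatography; a chiral vinyl ether could bias this centre. Elimination of ethanol with Me3SiOTf and i-Pr2NEt then gives 24.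

**Step 11 (first use of the cyclisation).** The same failure modes apply on the monomer. Fallback, from 15 back to 18: the aryl Grignard 16 is combined with the Boc aldehyde F1 and ethyl vinyl ether in the same way to give the 2-ethoxy-4-arylchroman F3, and ethanol is eliminated with Me3SiOTf and i-Pr2NEt.

**Step 12 (and step 16, same operation).** The enol-ether epoxide may rearrange by hydride shift to the chroman-3-one, or aryl transfer may occur without syn delivery. Fallback, from 18 back to 20: the epoxide is opened in acetone/methanol to the stable 2β-methoxy-3α-ol F4. The 3-OH is silylated with chloro[4-(benzyloxy)phenyl]dimethylsilane to give the silyl ether F5. SnCl4 then ionises the acetal, and the tethered aryl group is delivered by ipso substitution to the α face of C2 (silicon-tethered intramolecular C-arylation known for glycosyl donors). Aqueous fluoride work-up frees the 3-OH of 20.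

**Step 14 (and step 10).** The exchange reagent or the aryl Grignard may attack the cyclic carbonate, or slow exchange may end in loss of iodine by protonation. Fallback, from 21 back to 23: Miyaura borylation (Pd(dppf)Cl2, bis(pinacolato)diboron, KOAc) gives the pinacol boronate F6, which is added to aldehyde 3 under [Rh(OH)(cod)]2 catalysis in aqueous dioxane. These conditions do not affect carbonates.

**Step 8.** Competing bromination of the electron-rich ring at C6, rearrangement of the benzylic bromohydrin, or base-induced elimination may reduce the yield of carbonate. Fallback, from 12 back to 14: Woodward cis-hydroxylation (I2, AgOAc, wet AcOH) delivers both oxygens to the face of the aryl group through an acetoxonium ion and gives the all-cis 3-acetoxy-4-ol F7. Methanolysis (K2CO3, MeOH) gives the all-cis diol F8, which is closed to 14 with carbonyldiimidazole.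

**Step 18.** Hydrogenolysis may also remove the benzylic C4–OH of the bottom unit, or stop before all nine ethers are cleaved. Fallback, from 26 back to 28: the benzyl ethers are cleaved with BCl3 and pentamethylbenzene at −78 °C while the carbonate still deactivates C4–O, giving the nonaphenol carbonate F9. The carbonate is then removed by brief treatment with NaHCO3 in aqueous methanol under argon.

## Further compounds

F1 | step 15 | 3,4-bis(benzyloxy)-2-[(tert-butoxycarbonyl)oxy]benzaldehyde | O=Cc1ccc(OCc2ccccc2)c(OCc2ccccc2)c1OC(=O)OC(C)(C)C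
F2 | step 15 | 2-ethoxy-7,8-bis(benzyloxy)chroman with C6 of the middle unit of the protected dimer at C4 (β), C2 epimers | CCOC2C[C@@H](c3cc4c(c(OCc5ccccc5)c3OCc5ccccc5)O[C@H](c3ccc(OCc5ccccc5)cc3)[C@H](O)[C@H]4c3cc4c(c(OCc5ccccc5)c3OCc5ccccc5)O[C@H](c3ccc(OCc5ccccc5)cc3)[C@H](O6)[C@@H]4OC6=O)c3ccc(OCc5ccccc5)c(OCc5ccccc5)c3O2
F3 | step 11 | 2-ethoxy-7,8-bis(benzyloxy)chroman with C6 of carbonate 14 at C4 (β), C2 epimers | CCOC2C[C@@H](c3cc4c(c(OCc5ccccc5)c3OCc5ccccc5)O[C@H](c3ccc(OCc5ccccc5)cc3)[C@H](O6)[C@@H]4OC6=O)c3ccc(OCc5ccccc5)c(OCc5ccccc5)c3O2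
F4 | step 12 | 2β-methoxy-3α-hydroxy-7,8-bis(benzyloxy)chroman with C6 of carbonate 14 at C4 (β) | O1[C@@H](OC)[C@H](O)[C@@H](c3cc4c(c(OCc5ccccc5)c3OCc5ccccc5)O[C@H](c3ccc(OCc5ccccc5)cc3)[C@H](O6)[C@@H]4OC6=O)c2ccc(OCc5ccccc5)c(OCc5ccccc5)c21
F5 | step 12 | 3-O-{[4-(benzyloxy)phenyl]dimethylsilyl} ether of F4 | O1[C@@H](OC)[C@H](O[Si](C)(C)c2ccc(OCc5ccccc5)cc2)[C@@H](c3cc4c(c(OCc5ccccc5)c3OCc5ccccc5)O[C@H](c3ccc(OCc5ccccc5)cc3)[C@H](O6)[C@@H]4OC6=O)c2ccc(OCc5ccccc5)c(OCc5ccccc5)c21
F6 | step 14 | protected dimer 20 with a pinacolboryl group at C6 of the middle unit | C(c5ccccc5)Oc1ccc([C@H]2Oc3c(cc(B7OC(C)(C)C(C)(C)O7)c(OCc5ccccc5)c3OCc5ccccc5)[C@H](c3cc4c(c(OCc5ccccc5)c3OCc5ccccc5)O[C@H](c3ccc(OCc5ccccc5)cc3)[C@H](O6)[C@@H]4OC6=O)[C@H]2O)cc1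
F7 | step 8 | (2R,3R,4R)-7,8-bis(benzyloxy)-2-[4-(benzyloxy)phenyl]-4-hydroxychroman-3-yl acetate (all-cis) | c3cc4c(c(OCc5ccccc5)c3OCc5ccccc5)O[C@H](c3ccc(OCc5ccccc5)cc3)[C@H](OC(C)=O)[C@@H]4O
F8 | step 8 | (2R,3R,4R)-7,8-bis(benzyloxy)-2-[4-(benzyloxy)phenyl]chroman-3,4-diol (all-cis) | c3cc4c(c(OCc5ccccc5)c3OCc5ccccc5)O[C@H](c3ccc(OCc5ccccc5)cc3)[C@H](O)[C@@H]4O
F9 | step 18 | target trimer as its bottom-unit 3,4-carbonate, all phenols free | Oc1ccc([C@H]2Oc3c(ccc(O)c3O)[C@H](c3cc4c(c(O)c3O)O[C@H](c3ccc(O)cc3)[C@H](O)[C@H]4c3cc4c(c(O)c3O)O[C@H](c3ccc(O)cc3)[C@H](O6)[C@@H]4OC6=O)[C@H]2O)cc1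
A1 | alternative 1 | acetonide-protected bottom unit bearing at C6 the open-chain middle unit (3-O-benzyl, 2-bromo-3,4-bis(benzyloxy)phenyl at C4) as its C2 (S,S)-1,2-dicyclohexylethane-1,2-diol boronic ester | C(c5ccccc5)Oc1ccc([C@@H](B7O[C@@H](C6CCCCC6)[C@H](C6CCCCC6)O7)[C@H](OCc5ccccc5)[C@@H](c3cc4c(c(OCc5ccccc5)c3OCc5ccccc5)O[C@H](c3ccc(OCc5ccccc5)cc3)[C@H](O6)[C@@H]4OC6(C)C)c3ccc(OCc5ccccc5)c(OCc5ccccc5)c3Br)cc1
A2 | alternative 2 | acetonide-protected dimer carrying the top unit as 4-aryl-2-hydroxy-2,3,4,5,6,7-hexahydro-8H-chromen-8-one | OC1C[C@@H](c3cc4c(c(OCc5ccccc5)c3OCc5ccccc5)O[C@H](c3ccc(OCc5ccccc5)cc3)[C@H](OCc5ccccc5)[C@H]4c3cc4c(c(OCc5ccccc5)c3OCc5ccccc5)O[C@H](c3ccc(OCc5ccccc5)cc3)[C@H](O6)[C@@H]4OC6(C)C)C2=C(O1)C(=O)CCC2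
A3 | alternative 3 | protected trimer (bottom 3,4-acetonide, middle 3-O-benzyl) with top-unit 3-O-acetate and 4′-O-pivalate | CC(C)(C)C(=O)Oc1ccc([C@H]2Oc3c(ccc(OCc5ccccc5)c3OCc5ccccc5)[C@H](c3cc4c(c(OCc5ccccc5)c3OCc5ccccc5)O[C@H](c3ccc(OCc5ccccc5)cc3)[C@H](OCc5ccccc5)[C@H]4c3cc4c(c(OCc5ccccc5)c3OCc5ccccc5)O[C@H](c3ccc(OCc5ccccc5)cc3)[C@H](O6)[C@@H]4OC6(C)C)[C@H]2OC(C)=O)cc1
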